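All runs stem from a simulated flask for substances that don't exist; the scatter is artificial.

Start from elm, the earlier run, and hold it beside maple, the flask you care about. Both begin at 0.11 M substrate and add reagent in 3 portions, 1.5 min apart. But maple gets 1.2 equiv of reagent and elm 2.4 equiv, so maple has half of elm's charge.

| setting | maple | elm | flask |
|---|---|---|---|
| substrate | 0.11 M | 0.11 M | 0.11 M |
| reagent | 1.2 equiv (in portions, 3) | 2.4 equiv (in portions, 3) | 1.20 equiv (in portions, 3) |
| remark | the very flask that is asked about, followed so far; portions every 1.5 min | run made earlier; portions every 1.5 min | the portions of reagent follow each other after 1.5 min, the first at the start |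
| time |  |  | 2.5 h |

maple run (percent of the substrate charged)

| time / min | substrate / % | target / % | side product / % |
|---|---|---|---|
| 2.50 | 46.5 | 50.7 | 3.0 |
| 5.00 | 15.6 | 80.2 | 4.8 |
| 8.00 | 4.9 | 90.0 | 4.1 |
| 15.0 | 0.7 | 94.4 | 4.4 |
| 30.0 | 0.4 | 95.8 | 4.7 |

elm run (percent of the substrate charged)

| time / h | substrate / % | target / % | side product / % |
|---|---|---|---|
| 0.200 | 0.3 | 95.6 | 4.9 |
| 0.417 | 0 | 94.5 | 4.8 |
| 0.667 | 0.2 | 95.2 | 5.2 |
| 1.33 | 0.1 | 95.3 | 4.4 |
| 2.50 | 0 | 94.3 | 5.2 |

(standard deviation of a reading: 0.5 percentage points)

- the reaction counts as stopped when no species that holds the substrate changes by six tenths of a point or more over the second half of the time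

Elm is flat from 0.200 h on, with target near 95.6%, side product near 4.9% and substrate within the scatter of zero. So in elm the surplus reagent shows no loss of target beyond that scatter. At 30.0 min, maple reads 0.4% substrate, 95.8% target and 4.7% side product, which is nearly elm's end.

Why do they end alike? Assume that one reagent serves one substrate, and take the margin 0.200 equiv, the reagent charged minus the one equivalent the substrate needs. If it is positive and the reaction runs to its end, the substrate is the limiting reagent and the excess stays over. If it is negative, the shortfall stays behind as substrate. Elm's margin is 1.40 equiv, larger than maple's, but both are positive, so both should end with the substrate consumed, as elm's reading of 0% at 2.50 h shows for that run. Maple should keep 16.7% of its reagent.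

Now go to powers of ten, my own rough reckoning. Maple's substrate readings fall from 4.9% to 0.7% between 8.00 min and 15.0 min, which reads as one power of ten in about 8.28 min, though the lower reading stands close to its scatter of 0.5 percentage points. If that pace holds, the rest of the run holds about 16.3 such steps, so I expect substrate within the scatter of zero at 2.5 h.

- why nothing more happens at 2.5 h, or that something still does (all of the substrate has reacted / forward and back rates have come level / the reagent has run out first / it is still moving)
- conversion of substrate at 2.5 h
- amount of target at 2.5 h, in percent of the substrate charged
- amount of side product at 2.5 h, in percent of the substrate charged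

The forecast agrees: all of the substrate has reacted, with conversion 99.9%, target 95.1% and side product 4.8%. One of its grounds is “Reagent is not limiting: about 0.2 equiv should remain.”

    adduct → target (k = 0.700 s⁻¹)
    substrate + reagent ⇌ adduct (K = 0.510 L mol⁻¹, k = 0.310 L mol⁻¹ s⁻¹)
    adduct → side product (k = 0.0370 s⁻¹)

The flask ends like this: all of the substrate has reacted, with conversion 100%, target 95.0% and side product 5.02%. It keeps 17% of its reagent, against the 16.7% that the margin of 0.200 equiv named. At 2.50 h its slowest mode has a half-life of 0.0516 h, far shorter than the run of 2.5 h, and its substrate at 1.25 h already stands at 0%. A neighbouring flask, the same but with 0.720 equiv of reagent, has a margin of −0.280 equiv, and at 2.50 h it holds 0% of its reagent and 28% of the substrate.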